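The earlier runs and the new flask come from a simulation for an exercise; noise was put on by code.

Time separates what still moves late in a run from what has stopped moving.

| flask | starting complex | incoming ligand | remark | time |
|---|---|---|---|---|
| ash | 0.050 M | 0.036 M | run made earlier |  |
| maple | 0.050 M | 0.069 M | run made earlier |  |
| alder | 0.050 M | 0.071 M | run made earlier |  |
| Thursday's | 0.050 M | 0.0500 M |  | 6.0 min |
| Friday's | 0.050 M | 0.100 M |  | 6.0 min |

| run | time / min | starting complex / % | complex with one exchanged / % | complex with two exchanged / % | complex with three exchanged / % |
|---|---|---|---|---|---|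
| ash | 0.500 | 60.9 | 15.4 | 19.0 | 5.2 |
| ash | 1.50 | 62.7 | 9.6 | 23.5 | 3.9 |
| ash | 3.00 | 62.8 | 8.8 | 23.9 | 4.5 |
| ash | 4.00 | 62.9 | 7.9 | 24.3 | 4.3 |
| ash | 6.00 | 62.8 | 8.7 | 24.7 | 3.2 |
| maple | 0.500 | 39.8 | 11.3 | 35.4 | 14.3 |
| maple | 0.833 | 38.4 | 9.8 | 38.2 | 13.8 |
| maple | 1.50 | 37.9 | 9.5 | 40.9 | 12.7 |
| maple | 3.00 | 37.0 | 9.0 | 41.2 | 12.2 |
| maple | 6.00 | 35.7 | 8.8 | 43.6 | 13.9 |
| alder | 0.500 | 38.1 | 9.6 | 36.5 | 14.4 |
| alder | 0.833 | 37.7 | 8.7 | 39.7 | 14.4 |
| alder | 1.50 | 36.1 | 9.2 | 41.2 | 13.2 |
| alder | 3.00 | 35.3 | 8.2 | 43.6 | 12.2 |
| alder | 6.00 | 33.5 | 8.7 | 44.0 | 13.6 |

(standard deviation of a reading: 0.5 percentage points)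

- steps under discussion: starting complex + incoming ligand <-> leaving ligand + complex with one exchanged; complex with one exchanged + incoming ligand <-> leaving ligand + complex with two exchanged; complex with two exchanged + incoming ligand <-> leaving ligand + complex with three exchanged; complex with three exchanged + incoming ligand <-> leaving ligand + complex with four exchanged; leaving ligand -> by-product carried off

- which of these there is most of at the end, counted by the starting complex in it, Thursday's (complex with three exchanged / complex with two exchanged / complex with one exchanged / starting complex)
- which of these there is most of at the end, counted by the starting complex in it, Friday's (complex with three exchanged / complex with two exchanged / complex with one exchanged / starting complex)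
- final amount of the leader among these, as a percentage of the starting complex charged, in Thursday's
- final amount of the leader among these, as a percentage of the starting complex charged, in Friday's

Dividing the balance of the first exchange step by that of the second cancels both free ligands. What remains is Q: c(complex with one exchanged) squared, over c(starting complex) times c(complex with two exchanged). While those two steps hold balance, Q stays still even as the ligands change.

| run | cX/cM | Q at 0.500 min | Q at 1.50 min | Q at 6.00 min |
|---|---|---|---|---|
| ash | 0.720 | 0.205 | 0.0625 | 0.0488 |
| maple | 1.38 | 0.0906 | 0.0582 | 0.0498 |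
| alder | 1.42 | 0.0663 | 0.0569 | 0.0514 |

Read down the first Q column and the rows stand apart, ash higher than maple. Read across and each row falls, and the rows close up although their charges differ. In the last column a one-exchanged reading such as maple's 8.8 %, with a standard deviation of 0.5 percentage points, enters squared, so the three values do not differ beyond their scatter. This is a quasi-equilibrium as read, and the quantity to carry is the late split quotient 0.0500, the late value of that ratio of amounts.

Thursday's ratio 1.00 lies between ash and maple. A straight line between their last readings gives starting complex 51.3 % and two-exchanged 32.7 %, and Q then gives one-exchanged 9.16 %. Friday's ratio 2.00 lies beyond maple, where two-exchanged already stands above starting complex. So this reckoning, made apart from the forecast, puts starting complex above two-exchanged on Thursday's and names two-exchanged as Friday's leader, but gives Friday's no height.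

The forecast gives starting complex at 51 % for Thursday's and complex with two exchanged at 52 % for Friday's, with these grounds: “The two-exchanged species is favoured and the one-exchanged species stays scarce.”

The flask gives starting complex at 50.5 % on Thursday's and complex with two exchanged at 51.5 % on Friday's.

    starting complex + incoming ligand ⇌ leaving ligand + complex with one exchanged (K = 2.70, k = 2.50 M⁻¹ s⁻¹)
    complex with one exchanged + incoming ligand ⇌ leaving ligand + complex with two exchanged (K = 55.0, k = 6.30 M⁻¹ s⁻¹)
    complex with two exchanged + incoming ligand ⇌ leaving ligand + complex with three exchanged (K = 3.30, k = 2.60 M⁻¹ s⁻¹)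
    complex with three exchanged + incoming ligand ⇌ leaving ligand + complex with four exchanged (K = 0.110, k = 7.70 M⁻¹ s⁻¹)
    leaving ligand → by-product carried off (k = 0.00270 s⁻¹)

Q stands at 0.0501 in Thursday's and 0.0494 in Friday's at 6.0 min. In Friday's, from 3.00 min to 6.00 min, leaving ligand went from 0.0579 M to 0.0377 M while incoming ligand went from 8.39 % to 5.77 % of its charge. Over that stretch starting complex went from 17.6 % to 15.9 %. For Friday's starting complex at 6.0 min, the forecast has about 13 per cent and the flask 15.9 %; the leader is the same in both.

Friday's read at 2.5 min holds starting complex 17.9 % and two-exchanged 51.0 %, so Q gives one-exchanged 6.76 %. The computed amount is 6.72 %.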